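**Retrosynthetic overview**

1. The benzofuran furan ring is formed last: Sonogashira coupling of an ortho-iodoresorcinol carrying the geranyl chain (fragment 1) with an ethynyl-dihydrobenzofuran (fragment 2), then 5-endo-dig C–O closure in the same flask.
2. The dihydrofuran C–O bond and the R centre of fragment 2 come from a phenol-directed catalytic asymmetric epoxidation of an ortho-prenylphenol, followed by 5-exo epoxide opening with inversion (the new step).
3. The prenylphenol comes from 3,5-dimethoxybenzaldehyde: bromination, demethylation, Stille prenylation, Ohira–Bestmann alkyne formation.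
4. Fragment 1 comes from resorcinol: bis-MOM ether, two directed ortho-lithiations (geranyl bromide, then iodine), MOM removal.
5. Ring order: both benzene rings are bought; the dihydrofuran ring is made first (on fragment 2), the benzofuran furan ring last.

The enantiomer of the bishydroxamic acid ligand (BHA = trans-N,N'-dihydroxy-N,N'-bis(diphenylacetyl)cyclohexane-1,2-diamine) that gives the (S)-epoxide is used in step 9; the first run shows the sense of induction. Geranyl bromide and tributyl(3-methylbut-2-en-1-yl)stannane are taken as catalogue items.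

**Route**

Step 1
Reactants: 1 resorcinol (benzene-1,3-diol)
Product: 2 1,3-bis(methoxymethoxy)benzene
Conditions: NaH, MOMCl, DMF, 0 °C to rt
Reagents that add atoms: chloromethyl methyl ether (MOMCl), COCCl
Why: Double Williamson-type O-alkylation of the resorcinol dianion gives the base-stable bis-MOM acetal, which is the directing group for both lithiations that follow.

Step 2
Reactants: 2 1,3-bis(methoxymethoxy)benzene; 3 geranyl bromide ((2E)-1-bromo-3,7-dimethylocta-2,6-diene)
Product: 5 2-[(2E)-3,7-dimethylocta-2,6-dien-1-yl]-1,3-bis(methoxymethoxy)benzene, via aryllithium 4 (not isolated)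
Conditions: n-BuLi, THF, 0 °C to rt; then CuI (10 mol %), geranyl bromide, −78 °C to rt
Reagents that add atoms: none
Why: Directed ortho-metalation occurs at the carbon flanked by both OMOM groups, and copper-catalysed SN2 allylic substitution on geranyl bromide attaches the chain at its primary carbon with the E double bond untouched.

Step 3
Reactants: 5 2-[(2E)-3,7-dimethylocta-2,6-dien-1-yl]-1,3-bis(methoxymethoxy)benzene
Product: 7 1-iodo-3-[(2E)-3,7-dimethylocta-2,6-dien-1-yl]-2,4-bis(methoxymethoxy)benzene, via aryllithium 6 (not isolated)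
Conditions: n-BuLi, TMEDA, THF, −20 to 0 °C; then I2, −78 °C to rt
Reagents that add atoms: iodine, II
Why: A second directed ortho-metalation can only occur at the remaining position ortho to an OMOM group, and trapping the aryllithium with iodine places the iodide regiospecifically without exposing the alkenes to an electrophilic iodinating agent.

Step 4
Reactants: 7 1-iodo-3-[(2E)-3,7-dimethylocta-2,6-dien-1-yl]-2,4-bis(methoxymethoxy)benzene
Product: 8 2-[(2E)-3,7-dimethylocta-2,6-dien-1-yl]-4-iodobenzene-1,3-diol
Conditions: HCl (2 M aq), MeOH, 40 °C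
Reagents that add atoms: none
Why: Acid-catalysed transacetalisation with methanol cleaves both MOM ethers under conditions too mild to cyclise the ortho-geranyl phenol or hydrate its trisubstituted alkenes.

Step 5
Reactants: 9 3,5-dimethoxybenzaldehyde
Product: 10 2-bromo-3,5-dimethoxybenzaldehyde
Conditions: NBS, MeCN, rt
Reagents that add atoms: N-bromosuccinimide, O=C1CCC(=O)N1Br
Why: Electrophilic aromatic bromination goes ortho to one methoxy and para to the other because the site between the two methoxy groups is more hindered, a well-established outcome for this aldehyde.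

Step 6
Reactants: 10 2-bromo-3,5-dimethoxybenzaldehyde
Product: 11 2-bromo-3,5-dihydroxybenzaldehyde
Conditions: BBr3, CH2Cl2, −78 °C to rt; then H2O
Reagents that add atoms: none
Why: Lewis-acid ether cleavage with BBr3 removes both methyl groups while the aldehyde and aryl bromide survive, and it is done before the acid-sensitive prenyl group is present.

Step 7
Reactants: 11 2-bromo-3,5-dihydroxybenzaldehyde; 12 tributyl(3-methylbut-2-en-1-yl)stannane
Product: 13 3,5-dihydroxy-2-(3-methylbut-2-en-1-yl)benzaldehyde
Conditions: Pd(PPh3)4 (5 mol %), DMF, 90 °C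
Reagents that add atoms: none
Why: Stille cross-coupling at the aldehyde-activated C–Br bond transfers the prenyl group through its primary carbon under neutral conditions that tolerate the free phenols and the aldehyde.

Step 8
Reactants: 13 3,5-dihydroxy-2-(3-methylbut-2-en-1-yl)benzaldehyde
Product: 14 5-ethynyl-4-(3-methylbut-2-en-1-yl)benzene-1,3-diol
Conditions: dimethyl (1-diazo-2-oxopropyl)phosphonate, K2CO3 (4 equiv), MeOH, 0 °C to rt
Reagents that add atoms: dimethyl (1-diazo-2-oxopropyl)phosphonate (Ohira–Bestmann reagent), COP(=O)(OC)C(=[N+]=[N-])C(C)=O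
Why: Seyferth–Gilbert homologation with the Ohira–Bestmann reagent converts the aldehyde into the terminal alkyne under mild carbonate conditions, the phenoxides being meta to the carbonyl and so not deactivating it.

Step 9
Reactants: 14 5-ethynyl-4-(3-methylbut-2-en-1-yl)benzene-1,3-diol
Product: 16 (2R)-4-ethynyl-2-(2-hydroxypropan-2-yl)-2,3-dihydro-1-benzofuran-6-ol, via epoxide 15 (not isolated)
Conditions: Hf(OtBu)4 (10 mol %), the appropriate BHA ligand enantiomer (12 mol %), cumene hydroperoxide (1.5 equiv), DMPU, 4 Å MS, toluene, 0 °C; then K2CO3 (0.3 equiv), MeOH, rt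
Reagents that add atoms: cumene hydroperoxide, CC(C)(OO)c1ccccc1
Why: Proposed new method: a phenol-directed catalytic asymmetric epoxidation–cycloetherification in which the ortho phenol of 14 exchanges onto the chiral tetravalent hafnium bishydroxamate as an aryloxide, the cumyl peroxide bound to the same metal delivers oxygen intramolecularly to one face of the neighbouring trisubstituted alkene to set the (S)-epoxide 15, and carbonate then triggers 5-exo-tet opening at the secondary epoxide carbon by the same phenoxide with inversion, which forms the dihydrofuran C–O bond and the R centre and leaves the tertiary alcohol; the closest known reaction types are the hydroxyl-directed asymmetric epoxidation of homoallylic and bishomoallylic alcohols with zirconium or hafnium bishydroxamic acid catalysts and the racemic vanadium-catalysed epoxidation–cyclisation of 2-alkenylphenols, and a phenol as the anchoring group in an enantioselective version is what is new.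

Step 10
Reactants: 8 2-[(2E)-3,7-dimethylocta-2,6-dien-1-yl]-4-iodobenzene-1,3-diol; 16 (2R)-4-ethynyl-2-(2-hydroxypropan-2-yl)-2,3-dihydro-1-benzofuran-6-ol
Product: 18 mulberrofuran X, via alkynylphenol 17 (not isolated)
Conditions: Pd(PPh3)2Cl2 (5 mol %), CuI (5 mol %), Et3N, DMF, rt to 70 °C
Reagents that add atoms: none
Why: Sonogashira coupling of the aryl iodide with the terminal alkyne gives the ortho-alkynylphenol, whose hydroxyl ortho to the alkyne (the only one so placed) adds 5-endo-dig under the copper/amine conditions to form the benzofuran C–O bond.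

**Compound list**

1 | resorcinol (benzene-1,3-diol) | Oc1cccc(O)c1 | starting material
2 | 1,3-bis(methoxymethoxy)benzene | COCOc1cccc(OCOC)c1 | intermediate
3 | geranyl bromide ((2E)-1-bromo-3,7-dimethylocta-2,6-diene) | CC(C)=CCC/C(C)=C/CBr | starting material
4 | 2,6-bis(methoxymethoxy)phenyllithium | [Li]c1c(OCOC)cccc1OCOC | intermediate
5 | 2-[(2E)-3,7-dimethylocta-2,6-dien-1-yl]-1,3-bis(methoxymethoxy)benzene | CC(C)=CCC/C(C)=C/Cc1c(OCOC)cccc1OCOC | intermediate
6 | 3-[(2E)-3,7-dimethylocta-2,6-dien-1-yl]-2,4-bis(methoxymethoxy)phenyllithium | CC(C)=CCC/C(C)=C/Cc1c(OCOC)ccc([Li])c1OCOC | intermediate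
7 | 1-iodo-3-[(2E)-3,7-dimethylocta-2,6-dien-1-yl]-2,4-bis(methoxymethoxy)benzene | CC(C)=CCC/C(C)=C/Cc1c(OCOC)ccc(I)c1OCOC | intermediate
8 | 2-[(2E)-3,7-dimethylocta-2,6-dien-1-yl]-4-iodobenzene-1,3-diol | CC(C)=CCC/C(C)=C/Cc1c(O)ccc(I)c1O | intermediate
9 | 3,5-dimethoxybenzaldehyde | COc1cc(OC)cc(C=O)c1 | starting material
10 | 2-bromo-3,5-dimethoxybenzaldehyde | COc1cc(OC)c(Br)c(C=O)c1 | intermediate
11 | 2-bromo-3,5-dihydroxybenzaldehyde | Oc1cc(O)c(Br)c(C=O)c1 | intermediate
12 | tributyl(3-methylbut-2-en-1-yl)stannane | CCCC[Sn](CCCC)(CCCC)CC=C(C)C | starting material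
13 | 3,5-dihydroxy-2-(3-methylbut-2-en-1-yl)benzaldehyde | CC(C)=CCc1c(O)cc(O)cc1C=O | intermediate
14 | 5-ethynyl-4-(3-methylbut-2-en-1-yl)benzene-1,3-diol | CC(C)=CCc1c(O)cc(O)cc1C#C | intermediate
15 | 4-{[(2S)-3,3-dimethyloxiran-2-yl]methyl}-5-ethynylbenzene-1,3-diol | C#Cc1cc(O)cc(O)c1C[C@@H]1OC1(C)C | intermediate
16 | (2R)-4-ethynyl-2-(2-hydroxypropan-2-yl)-2,3-dihydro-1-benzofuran-6-ol | C#Cc1cc(O)cc2c1C[C@H](C(C)(C)O)O2 | intermediate
17 | 2-[(2E)-3,7-dimethylocta-2,6-dien-1-yl]-4-{[(2R)-6-hydroxy-2-(2-hydroxypropan-2-yl)-2,3-dihydro-1-benzofuran-4-yl]ethynyl}benzene-1,3-diol | CC(C)=CCC/C(C)=C/Cc1c(O)ccc(C#Cc2cc(O)cc3c2C[C@H](C(C)(C)O)O3)c1O | intermediate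
18 | mulberrofuran X ((2R)-4-{7-[(2E)-3,7-dimethylocta-2,6-dien-1-yl]-6-hydroxy-1-benzofuran-2-yl}-2-(2-hydroxypropan-2-yl)-2,3-dihydro-1-benzofuran-6-ol) | CC(C)=CCC/C(C)=C/Cc1c(O)ccc2cc(-c3cc(O)cc4c3C[C@H](C(C)(C)O)O4)oc12 | target

**Step count and risks**

Total step count: 10. Longest linear sequence: 6 (steps 5, 6, 7, 8, 9, 10); the other branch is 5 (steps 1, 2, 3, 4, 10).

The three steps most likely to fail:

Step 9 (the new step). The resorcinol unit may bind the hafnium catalyst unproductively, the enantioselectivity may be poor, or the epoxide may open 6-endo to a chromanol. The fallback uses known chemistry and sets out from 14. TBSCl and imidazole in DMF give 1,3-bis(tert-butyldimethylsilyloxy)-5-ethynyl-4-(3-methylbut-2-en-1-yl)benzene F1. Shi epoxidation with the enantiomer of the fructose-derived Shi ketone (KHSO5 as Oxone, K2CO3 buffer, MeCN/dimethoxymethane, 0 °C) gives (3S)-3-[2,4-bis(tert-butyldimethylsilyloxy)-6-ethynylbenzyl]-2,2-dimethyloxirane F2. TBAF in THF then removes both silyl groups, and the ortho phenoxide closes 5-exo with inversion, so the fallback comes back to the route at 16.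

Step 10. The free, electron-rich iodoresorcinol 8 may couple sluggishly or lose iodine, and the alkyne may homocouple. The fallback sets out from 7 and 16 and keeps the MOM groups through the coupling. Sonogashira coupling (Pd(PPh3)2Cl2, CuI, Et3N, THF, 50 °C) gives the bis-MOM diaryl alkyne F3. HCl in MeOH at 40 °C removes the MOM groups, so the fallback comes back to the route at 17, now isolated. Compound 17 is then closed to 18 with Cs2CO3 in DMF at 60 °C as a separate operation.

Step 7. The prenyl group may transfer through its tertiary carbon, the free phenol may protonate the allylic stannane, and the doubly ortho-substituted bromide may react slowly. The fallback sets out from 11. Stille coupling with allyltributylstannane (Pd(PPh3)4, DMF, 80 °C), which has no regiochemical issue, gives 2-allyl-3,5-dihydroxybenzaldehyde F4. Olefin cross-metathesis with excess 2-methylbut-2-ene (second-generation Grubbs catalyst, CH2Cl2, 40 °C) then builds the prenyl group, so the fallback comes back to the route at 13.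

**Further compounds**

F1 | step 9 | 1,3-bis(tert-butyldimethylsilyloxy)-5-ethynyl-4-(3-methylbut-2-en-1-yl)benzene | CC(C)=CCc1c(O[Si](C)(C)C(C)(C)C)cc(O[Si](C)(C)C(C)(C)C)cc1C#C
F2 | step 9 | (3S)-3-[2,4-bis(tert-butyldimethylsilyloxy)-6-ethynylbenzyl]-2,2-dimethyloxirane | C#Cc1cc(O[Si](C)(C)C(C)(C)C)cc(O[Si](C)(C)C(C)(C)C)c1C[C@@H]1OC1(C)C
F3 | step 10 | (2R)-4-({3-[(2E)-3,7-dimethylocta-2,6-dien-1-yl]-2,4-bis(methoxymethoxy)phenyl}ethynyl)-2-(2-hydroxypropan-2-yl)-2,3-dihydro-1-benzofuran-6-ol | CC(C)=CCC/C(C)=C/Cc1c(OCOC)ccc(C#Cc2cc(O)cc3c2C[C@H](C(C)(C)O)O3)c1OCOC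
F4 | step 7 | 2-allyl-3,5-dihydroxybenzaldehyde | C=CCc1c(O)cc(O)cc1C=O
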